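## Structural features

The target is a 1,2-dihydronaphthalene. Ring A is a catechol (hydroxyls on C6 and C7), and ring B carries the C3=C4 double bond conjugated to ring A, a carboxylic acid on C3 and another on C2. C1 of ring B is joined by a single C–C bond to C4' of a 2-oxo-2H-pyran-6-carboxylic acid. C1 and C2 are adjacent stereocentres, (1R,2S), with the pyranonyl group and the C2 carboxyl trans. The fragile parts are the 2-pyranone (opened by hydroxide, amines and hard nucleophiles), the catechol and the dihydronaphthalene (air oxidation to quinone or naphthalene), and the C1–H bond, which is benzylic and vinylogously alpha to the lactone carbonyl, so base can erase C1. The real difficulty is the absolute configuration at C1, a methine between two sp2 rings, which has to be set without base. C2 is easier, because trans is the thermodynamic arrangement and C2–H sits alpha to a carboxyl. The key step uses two facts: C1 is attached to C8a and is para to the C6 oxygen, so a C1 carbinol with a free C6 phenol is a latent ring A para-quinone methide that is electrophilic at C1; and C2, when it carries two esters, is a soft carbon nucleophile held beside C1 by the C3=C4 double bond on C4a. Only O6 is conjugated with C1, so O7 can stay methylated until the end.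

## Logic of the disconnections

21 to 20: the four carboxylic acids are taken back to ethyl esters and a second carboxyl is put back on C2 (the C2–CO2 bond). The trans C1/C2 relationship is thermodynamic, so C2 needs no stereocontrol of its own. As a geminal diester C2 is not stereogenic, which leaves C1 as the only centre to control and supplies the malonate nucleophile. The forward step must hydrolyse and decarboxylate in acid, because base would open the pyranone and epimerise C1.

20 to 19: the O7–CH3 bond is re-formed. This keeps the two ring A oxygens different, so that only O6 can drive quinone methide formation, and it traces back to a bromo-aldehyde (6) that is sold with this pattern. The forward step must cleave one aryl methyl ether at low temperature without attacking the pyranone.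

19 to 18: the C1–C2 bond is cut and ring B is opened. This removes the only stereocentre that needs absolute control and turns the bicycle into an open diaryl carbinol whose own configuration does not matter, since both enantiomers pass through the same planar intermediate. The forward step needs a chiral acid that ionises the carbinol and selects one face, a free C6 phenol, an enolisable malonate and the (E)-alkene.

18 to 17: the O6–Si bond is re-formed. 18 can cyclise without a catalyst, which would give racemic material, so its phenol is revealed only immediately before the key step. The forward step must be a desilylation that is neither acidic nor basic.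

17 to 12 and 15 (through 16): the C3=C4 double bond is cut. The saturated analogue of 15 cannot be condensed with an aldehyde, because its acidic carbon is the methine between two esters and the resulting aldol adduct cannot dehydrate. The three-ester unit is therefore delivered as phosphorus ylide 16, which forms the trisubstituted alkene under neutral conditions with the aryl group trans to the conjugated ester. The forward step requires 12 to react through its open hydroxy-aldehyde form.

15 to 13 and 14: the C=C bond is cut. Both halves are commercial and the ketone partner is highly electrophilic and not enolisable.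

12 to 8 and 5: the C1–C8a bond is cut, together with the lactol C–O bond. This divides the molecule into two halves of similar size. The aryl-metal reagent (9, then 10) must choose the aldehyde of 5 over its lactone and ester. The ortho aldehyde travels as an acetal (11) and is released into a lactol (12), which keeps carbinol and aldehyde protected by each other until the olefination.

8 to 6 (through 7): the O–Si bond and the two acetal C–O bonds are cut, leaving the commercial bromo-aldehyde.

5 to 4, then 4 to 1 and 2 (through 3): the aldehyde oxygen is removed to a methyl group, then the lactone C–O bond and the C–C bond between the oxalyl carbon and the gamma-carbon of 2 are cut. This gives two bulk esters. The forward steps need gamma-selective acylation and a methyl oxidation that the lactone carbonyl activates.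

## Other disconnections considered

Alternative 1: The cut is inside the pyranone. The lactone C–O bond is opened and the heterocycle is traced back to a 3,4-dihydroxyphenyl ring on C1, as in dimethyl (1R,2S)-1-(3,4-dihydroxyphenyl)-6,7-dimethoxy-1,2-dihydronaphthalene-2,3-dicarboxylate A1. In the forward step O2 with FeCl2 (divalent iron) and 1,4,7-triazacyclononane would cleave the pendant catechol between its C4 and C5, the C3 enol oxygen would close onto the new aldehyde, and in-pot oxidation of the hemiacetal would give the pyranone acid A2.
- In its favour: the route is biomimetic, and the pyranone carboxyl arrives at the correct oxidation level. The fragile pyranone appears only at the end, which is better than the chosen plan, where it is carried through an organometallic addition. A1 also has the skeleton of a classical 1-aryl-dihydronaphthalene lignan, for which trans-selective syntheses are established.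
- Against it: three cleavage modes compete (intradiol, proximal extradiol, distal extradiol) and only the distal one gives A2. Simple iron/triazacyclononane systems are most reliable on hindered catechols. O2 and iron also threaten the doubly activated C1–H and aromatisation of ring B. Ring A must be a dimethyl ether to survive, so two methyl ethers must be cleaved afterwards instead of one.
- Comparison: on mechanism the chosen polar ring closure is far better defined. On step economy the alternative could be equal or shorter if A1 is made by oxidative coupling. It sets no stereocentre, however, so both C1 and C2 need a separate asymmetric solution.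

Alternative 2: The cut removes the O1'–C6' and C4'–C5' bonds of the pyranone. This leaves the C1 propiolic acid A3 and the silyl propargyl ether A4. In the forward step Ph3PAuCl with AgOTf (monovalent gold) would add the acid across A4 to an enol ester, whose alkene then attacks the gold-activated ynoate to give A5.
- In its favour: the mechanism dictates the 4,6-substitution of the pyranone, and on this point it is superior to any condensation approach. It is convergent, and the conditions are neutral and catalytic. The chosen plan equals it on pyranone regiochemistry only because its pyranone is bought in with a fixed pattern.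
- Against it: A3 is a 1,5-enyne flanked by ester carbonyls, so gold could divert it into cycloisomerisation or lactone formation. Its C1–H is propargylic and benzylic and invites allene formation, with loss of both stereocentres. C6' arrives as CH2OSi, two oxidation levels below the acid, so desilylation, two oxidations, ester hydrolysis and double demethylation follow.
- Comparison: the key step of the alternative sets no stereocentre, whereas the chosen one sets C1 catalytically. After the key step the alternative needs at least five steps against two, so it is the weaker on step economy.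

Alternative 3: The cut removes three ring bonds (C4a–C8a, C5–C6, C7–C8). This leaves the enediyne A6, which already carries C1 with its configuration, and the diborylalkyne A7. In the forward step CpCo(CO)2 (monovalent cobalt) would cotrimerise the two terminal alkynes of A6 with A7 to build rings A and B at once, giving the bis-boronate A8.
- In its favour: it forms the most bonds per step. The two C–B bonds are a masked catechol, so ring A needs no oxygen protecting groups and no BBr3, which is a real advantage over the chosen plan. A8 has the carbon skeleton of 19, so the endgame is equally short.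
- Against it: the stereochemical problem is moved into A6, whose C1 is propargylic and attached to the pyranone. It is hard to make enantioenriched and easy to racemise under the heat or light that CpCo(CO)2 requires. The 2-pyranone is itself a diene and an alkyne partner toward cobaltacycles. Oxidation of the C–B bonds must avoid basic peroxide.
- Comparison: on structure and late-stage step economy it is the equal or the better of the chosen plan. On mechanism and on access to the precursor it is clearly less secure.

Key step: step 8

The enantiomer of the phosphoric acid that leads to (1R)-19 is used in this step; both enantiomers are commercial.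

## Route

Step 1
Reactants: 1 diethyl oxalate; 2 ethyl 3-methylbut-2-enoate
Product: 4 ethyl 4-methyl-2-oxo-2H-pyran-6-carboxylate, via potassium dienolate 3 (not isolated)
Conditions: KOEt, Et2O/EtOH, 0 °C → rt; then HCl in EtOH, 78 °C
Reagents that add atoms: none
Why: Vinylogous Claisen condensation: the dienolate of 2 is acylated at its gamma-carbon by the non-enolisable diester 1 and the product is trapped as the stabilised enolate 3; acid then lets the enol oxygen lactonise onto the (Z)-enoate ester, driven by formation of the conjugated 2-pyranone, while ethanolic HCl keeps the C6 carboxyl as its ethyl ester.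

Step 2
Reactants: 4 ethyl 4-methyl-2-oxo-2H-pyran-6-carboxylate
Product: 5 ethyl 4-formyl-2-oxo-2H-pyran-6-carboxylate
Conditions: SeO2, 1,4-dioxane, 100 °C
Reagents that add atoms: selenium dioxide, O=[Se]=O
Why: Riley oxidation: the methyl group is vinylogously activated by the lactone carbonyl, as in 4-methylcoumarins, so the ene reaction and [2,3]-shift take place there and lead to the aldehyde; no other C–H bond of 4 is comparably activated.

Step 3
Reactants: 6 2-bromo-5-hydroxy-4-methoxybenzaldehyde
Product: 8 [4-bromo-5-(dimethoxymethyl)-2-methoxyphenoxy](tert-butyl)dimethylsilane, via phenol acetal 7 (not isolated)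
Conditions: HC(OMe)3, MeOH, p-TsOH·H2O (cat.), rt; Et3N, evaporate; then TBSCl, imidazole, DMF, rt
Reagents that add atoms: methanol, CO; tert-butyldimethylsilyl chloride, CC(C)(C)[Si](C)(C)Cl
Why: Acid-catalysed acetalisation with the orthoformate as water scavenger masks the aldehyde against the organolithium, and silylation removes the acidic phenol proton; the silyl ether is chosen because fluoride can remove it later without acid or base.

Step 4
Reactants: 8 [4-bromo-5-(dimethoxymethyl)-2-methoxyphenoxy](tert-butyl)dimethylsilane; 5 ethyl 4-formyl-2-oxo-2H-pyran-6-carboxylate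
Product: 12 ethyl 4-[5-{[tert-butyl(dimethyl)silyl]oxy}-3-hydroxy-6-methoxy-1,3-dihydro-2-benzofuran-1-yl]-2-oxo-2H-pyran-6-carboxylate (racemic; both lactol epimers), via aryllithium 9 (not isolated), via arylmagnesium bromide 10 (not isolated), via carbinol acetal 11 (not isolated)
Conditions: n-BuLi, THF, −78 °C; MgBr2·OEt2, −78 °C; then into 5, THF, −78 °C; then 1 M aq HCl, THF, 0 °C → rt
Reagents that add atoms: water, O
Why: Bromine–lithium exchange is faster at −78 °C than attack on the silyl ether or acetal, and transmetalation to the less basic arylmagnesium species with inverse addition should favour 1,2-addition to the very electrophilic aldehyde over attack on the lactone or ester of 5; dilute acid then hydrolyses the dimethyl acetal and the neighbouring carbinol captures the aldehyde as a five-membered lactol, which protects both groups (the carbinol configuration is erased in step 8).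

Step 5
Reactants: 13 diethyl 2-oxopropanedioate; 14 ethyl 2-(triphenyl-λ5-phosphanylidene)acetate
Product: 15 triethyl ethene-1,1,2-tricarboxylate
Conditions: CH2Cl2, 0 °C → rt
Reagents that add atoms: none
Why: Wittig olefination of a highly electrophilic, non-enolisable ketone with a stabilised ylide; alkene geometry is not an issue because one alkene carbon carries two identical esters.

Step 6
Reactants: 12 ethyl 4-[5-{[tert-butyl(dimethyl)silyl]oxy}-3-hydroxy-6-methoxy-1,3-dihydro-2-benzofuran-1-yl]-2-oxo-2H-pyran-6-carboxylate; 15 triethyl ethene-1,1,2-tricarboxylate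
Product: 17 ethyl 4-{[4-{[tert-butyl(dimethyl)silyl]oxy}-5-methoxy-2-[(1E)-2,3,3-tris(ethoxycarbonyl)prop-1-en-1-yl]phenyl](hydroxy)methyl}-2-oxo-2H-pyran-6-carboxylate (racemic), via phosphorus ylide 16 (not isolated)
Conditions: PPh3, toluene, rt; then 12, PhCO2H (cat.), 90 °C
Reagents that add atoms: none
Why: Conjugate addition of the phosphine to alkylidene malonate 15 and a proton shift give the ester-stabilised ylide 16 (the phosphonium-bearing carbon is the more acidic site), which olefinates the open hydroxy-aldehyde form of lactol 12 in a Wittig reaction; alpha-substituted ester ylides place the aryl group trans to the conjugated ester, which is the (E)-geometry that holds C2 next to C1, and the neutral medium spares the pyranone while the silyl ether prevents cyclisation at this temperature.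

Step 7
Reactants: 17 ethyl 4-{[4-{[tert-butyl(dimethyl)silyl]oxy}-5-methoxy-2-[(1E)-2,3,3-tris(ethoxycarbonyl)prop-1-en-1-yl]phenyl](hydroxy)methyl}-2-oxo-2H-pyran-6-carboxylate
Product: 18 ethyl 4-{hydroxy[4-hydroxy-5-methoxy-2-[(1E)-2,3,3-tris(ethoxycarbonyl)prop-1-en-1-yl]phenyl]methyl}-2-oxo-2H-pyran-6-carboxylate (racemic)
Conditions: Bu4NF, AcOH (1:1), THF, 0 °C
Reagents that add atoms: none
Why: Fluoride cleaves the aryl silyl ether quickly, and the acetic acid buffer keeps the medium near neutral so that the pyranone is not opened, the malonate is not deprotonated and the carbinol is not ionised; 18 is used at once.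

Step 8
Reactants: 18 ethyl 4-{hydroxy[4-hydroxy-5-methoxy-2-[(1E)-2,3,3-tris(ethoxycarbonyl)prop-1-en-1-yl]phenyl]methyl}-2-oxo-2H-pyran-6-carboxylate
Product: 19 triethyl (1R)-1-[6-(ethoxycarbonyl)-2-oxo-2H-pyran-4-yl]-6-hydroxy-7-methoxynaphthalene-2,2,3(1H)-tricarboxylate
Conditions: 3,3'-bis(2,4,6-triisopropylphenyl)-1,1'-binaphthyl-2,2'-diyl hydrogen phosphate (10 mol %, the enantiomer leading to (1R)-19), toluene (0.02 M), 3 Å MS, 25 °C
Reagents that add atoms: none
Why: The phosphoric acid protonates the carbinol hydroxyl of either enantiomer of 18 and water leaves with electron push from the para C6 phenol, so both enantiomers converge on one planar ring A para-quinone methide that stays hydrogen-bonded to the chiral phosphate. The malonate C2–H, further acidified by conjugation through C3=C4, enolises; the enol hydroxyl binds the phosphoryl oxygen while the P–OH holds the quinone methide oxygen, so C2 adds to the methide carbon C1 and ring A rearomatises. The closest known reaction type is the chiral phosphoric acid-catalysed 1,6-addition of 1,3-dicarbonyl compounds to para-quinone methides generated in situ from para-hydroxybenzyl alcohols, run here intramolecularly. Ring B closes in the 6-endo-trig mode with respect to the C1=C8a bond, and the (E)-alkene leaves C2 as the only nucleophilic atom within reach of C1. The new stereocentre C1 is controlled by the catalyst, whose two 2,4,6-triisopropylphenyl groups shield one face of the quinone methide; its geometry is fixed with the pyranonyl group syn to C8–H by allylic strain against the C4a side arm. The catalysed pathway has to outrun uncatalysed ionisation, which is secured by unmasking the phenol only in step 7, by the non-polar solvent and by the electron-poor pyranonyl group that slows unassisted ionisation. Intramolecular capture has to beat intermolecular ether formation, which high dilution and the pre-organised arm provide. Because C2 is quaternary in 19, there is no epimerisable C2–H beside the new centre.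

Step 9
Reactants: 19 triethyl (1R)-1-[6-(ethoxycarbonyl)-2-oxo-2H-pyran-4-yl]-6-hydroxy-7-methoxynaphthalene-2,2,3(1H)-tricarboxylate
Product: 20 triethyl (1R)-1-[6-(ethoxycarbonyl)-2-oxo-2H-pyran-4-yl]-6,7-dihydroxynaphthalene-2,2,3(1H)-tricarboxylate
Conditions: BBr3, CH2Cl2, −78 → 0 °C; then H2O
Reagents that add atoms: none
Why: Lewis acid cleavage of an aryl methyl ether: the neighbouring C6 phenol forms an aryloxyborane that delivers bromide to the adjacent O–CH3, so the guaiacol unit should be demethylated at low temperature while the ethyl esters and the pyranone are only coordinated; these non-basic conditions offer no path for epimerisation at C1.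

Step 10
Reactants: 20 triethyl (1R)-1-[6-(ethoxycarbonyl)-2-oxo-2H-pyran-4-yl]-6,7-dihydroxynaphthalene-2,2,3(1H)-tricarboxylate
Product: 21 (1R,2S)-1-(6-carboxy-2-oxo-2H-pyran-4-yl)-6,7-dihydroxy-1,2-dihydronaphthalene-2,3-dicarboxylic acid
Conditions: 6 M aq HCl/AcOH (1:1), 100 °C, argon
Reagents that add atoms: water, O
Why: Acid-catalysed hydrolysis of all four ethyl esters, to which the 2-pyranone is stable (unlike to base), followed by decarboxylation of the geminal diacid at C2 through its cyclic transition state; the new C2–H, alpha to a carboxyl and allylic to C3=C4, equilibrates in hot acid to the trans arrangement with the C1 pyranonyl and C2 carboxyl pseudoaxial on opposite faces, which is (1R,2S), while C1 is not enolisable in acid.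

## Compound list

1 | diethyl oxalate | CCOC(=O)C(=O)OCC | starting material
2 | ethyl 3-methylbut-2-enoate | CCOC(=O)C=C(C)C | starting material
3 | potassium (2Z,4Z)-1,6-diethoxy-4-methyl-1,6-dioxohexa-2,4-dien-2-olate | CCOC(=O)/C([O-])=C/C(C)=C\C(=O)OCC.[K+] | intermediate (not isolated)
4 | ethyl 4-methyl-2-oxo-2H-pyran-6-carboxylate | CCOC(=O)c1cc(C)cc(=O)o1 | intermediate
5 | ethyl 4-formyl-2-oxo-2H-pyran-6-carboxylate | CCOC(=O)c1cc(C=O)cc(=O)o1 | intermediate
6 | 2-bromo-5-hydroxy-4-methoxybenzaldehyde | COc1cc(Br)c(C=O)cc1O | starting material
7 | 4-bromo-5-(dimethoxymethyl)-2-methoxyphenol | COc1cc(Br)c(C(OC)OC)cc1O | intermediate (not isolated)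
8 | [4-bromo-5-(dimethoxymethyl)-2-methoxyphenoxy](tert-butyl)dimethylsilane | COc1cc(Br)c(C(OC)OC)cc1O[Si](C)(C)C(C)(C)C | intermediate
9 | {4-[(tert-butyldimethylsilyl)oxy]-2-(dimethoxymethyl)-5-methoxyphenyl}lithium | COc1cc([Li])c(C(OC)OC)cc1O[Si](C)(C)C(C)(C)C | intermediate (not isolated)
10 | bromo{4-[(tert-butyldimethylsilyl)oxy]-2-(dimethoxymethyl)-5-methoxyphenyl}magnesium | COc1cc([Mg]Br)c(C(OC)OC)cc1O[Si](C)(C)C(C)(C)C | intermediate (not isolated)
11 | ethyl 4-{[4-{[tert-butyl(dimethyl)silyl]oxy}-2-(dimethoxymethyl)-5-methoxyphenyl](hydroxy)methyl}-2-oxo-2H-pyran-6-carboxylate (racemic) | CCOC(=O)c1cc(C(O)c2cc(OC)c(O[Si](C)(C)C(C)(C)C)cc2C(OC)OC)cc(=O)o1 | intermediate (not isolated)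
12 | ethyl 4-[5-{[tert-butyl(dimethyl)silyl]oxy}-3-hydroxy-6-methoxy-1,3-dihydro-2-benzofuran-1-yl]-2-oxo-2H-pyran-6-carboxylate (racemic; both lactol epimers) | CCOC(=O)c1cc(C2OC(O)c3cc(O[Si](C)(C)C(C)(C)C)c(OC)cc32)cc(=O)o1 | intermediate
13 | diethyl 2-oxopropanedioate | CCOC(=O)C(=O)C(=O)OCC | starting material
14 | ethyl 2-(triphenyl-λ5-phosphanylidene)acetate | CCOC(=O)C=P(c1ccccc1)(c1ccccc1)c1ccccc1 | starting material
15 | triethyl ethene-1,1,2-tricarboxylate | CCOC(=O)C=C(C(=O)OCC)C(=O)OCC | intermediate
16 | triethyl 2-(triphenyl-λ5-phosphanylidene)ethane-1,1,2-tricarboxylate | CCOC(=O)C(=P(c1ccccc1)(c1ccccc1)c1ccccc1)C(C(=O)OCC)C(=O)OCC | intermediate (not isolated)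
17 | ethyl 4-{[4-{[tert-butyl(dimethyl)silyl]oxy}-5-methoxy-2-[(1E)-2,3,3-tris(ethoxycarbonyl)prop-1-en-1-yl]phenyl](hydroxy)methyl}-2-oxo-2H-pyran-6-carboxylate (racemic) | CCOC(=O)C(C(=O)OCC)/C(C(=O)OCC)=C\c1cc(O[Si](C)(C)C(C)(C)C)c(OC)cc1C(O)c1cc(C(=O)OCC)oc(=O)c1 | intermediate
18 | ethyl 4-{hydroxy[4-hydroxy-5-methoxy-2-[(1E)-2,3,3-tris(ethoxycarbonyl)prop-1-en-1-yl]phenyl]methyl}-2-oxo-2H-pyran-6-carboxylate (racemic) | CCOC(=O)C(C(=O)OCC)/C(C(=O)OCC)=C\c1cc(O)c(OC)cc1C(O)c1cc(C(=O)OCC)oc(=O)c1 | intermediate
19 | triethyl (1R)-1-[6-(ethoxycarbonyl)-2-oxo-2H-pyran-4-yl]-6-hydroxy-7-methoxynaphthalene-2,2,3(1H)-tricarboxylate | CCOC(=O)C1=Cc2cc(O)c(OC)cc2[C@@H](c2cc(C(=O)OCC)oc(=O)c2)C1(C(=O)OCC)C(=O)OCC | intermediate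
20 | triethyl (1R)-1-[6-(ethoxycarbonyl)-2-oxo-2H-pyran-4-yl]-6,7-dihydroxynaphthalene-2,2,3(1H)-tricarboxylate | CCOC(=O)C1=Cc2cc(O)c(O)cc2[C@@H](c2cc(C(=O)OCC)oc(=O)c2)C1(C(=O)OCC)C(=O)OCC | intermediate
21 | (1R,2S)-1-(6-carboxy-2-oxo-2H-pyran-4-yl)-6,7-dihydroxy-1,2-dihydronaphthalene-2,3-dicarboxylic acid | O=C(O)C1=Cc2cc(O)c(O)cc2[C@@H](c2cc(C(=O)O)oc(=O)c2)[C@@H]1C(=O)O | target

## Step count and least certain steps

Total: 10 steps. Longest linear sequence: 8 steps (steps 1, 2, 4, 6, 7, 8, 9, 10, from 1 and 2 to 21).

Step 8 (key step). The most likely failures are slow ionisation, because the pyranonyl group destabilises the quinone methide and a malonate diester enolises poorly under a Brønsted acid; an uncatalysed racemic closure that competes with the catalysed one; and insufficient discrimination between the two faces of the quinone methide. The fallback gives up catalytic induction. It sets out from 18, closes ring B with a catalytic amount of Sc(OTf)3 in CH2Cl2 to give racemic triethyl 1-[6-(ethoxycarbonyl)-2-oxo-2H-pyran-4-yl]-6-hydroxy-7-methoxynaphthalene-2,2,3(1H)-tricarboxylate F1, and separates the enantiomers by preparative supercritical fluid chromatography on an amylose carbamate phase. The (1R)-enantiomer is 19, where the route is rejoined.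

Step 6. The olefination may stall because the aldehyde is masked as a lactol and the ylide is hindered. The free carbinol may also add to the new acrylate in an oxa-Michael closure, and the bulky malonyl group may erode the E/Z preference. The fallback removes the lactol from the problem. It sets out from 11, isolated after an NH4Cl quench in place of the acid treatment. Silylation with TESOTf and 2,6-lutidine gives ethyl 4-{[4-{[tert-butyl(dimethyl)silyl]oxy}-2-(dimethoxymethyl)-5-methoxyphenyl][(triethylsilyl)oxy]methyl}-2-oxo-2H-pyran-6-carboxylate F2. Pyridinium p-toluenesulfonate in wet acetone at 0 °C releases the open aldehyde ethyl 4-{[4-{[tert-butyl(dimethyl)silyl]oxy}-2-formyl-5-methoxyphenyl][(triethylsilyl)oxy]methyl}-2-oxo-2H-pyran-6-carboxylate F3. Ylide 16 (from 15 and PPh3) converts it into ethyl 4-{[4-{[tert-butyl(dimethyl)silyl]oxy}-5-methoxy-2-[(1E)-2,3,3-tris(ethoxycarbonyl)prop-1-en-1-yl]phenyl][(triethylsilyl)oxy]methyl}-2-oxo-2H-pyran-6-carboxylate F4, and Bu4NF/AcOH removes both silyl groups to return to the route at 18.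

Step 4. The aryl-metal reagent may attack the lactone carbonyl, the ester or a ring position of 5 instead of the aldehyde, and the organolithium may attack the silyl ether. The fallback replaces the polar organometallic addition by a catalytic one. It sets out from 8: bromine–lithium exchange and quenching with 2-isopropoxy-4,4,5,5-tetramethyl-1,3,2-dioxaborolane give tert-butyl[5-(dimethoxymethyl)-2-methoxy-4-(4,4,5,5-tetramethyl-1,3,2-dioxaborolan-2-yl)phenoxy]dimethylsilane F5. This is added to 5 with [Rh(OH)(cod)]2 (monovalent rhodium) in dioxane/water at 60 °C, conditions that tolerate esters and lactones. The product is 11, which the acid treatment of step 4 takes on to 12.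

Step 2. Over-oxidation to the carboxylic acid, incomplete conversion and degradation of the ring at 100 °C are the likely problems. The fallback changes from direct C–H oxidation to halogenation and oxygen transfer. It sets out from 4: radical bromination (N-bromosuccinimide, azobisisobutyronitrile, PhCF3, 80 °C) gives ethyl 4-(bromomethyl)-2-oxo-2H-pyran-6-carboxylate F6, and 4-methylmorpholine N-oxide in MeCN at rt converts the bromide into the aldehyde, rejoining the route at 5.

Step 10. Hydrolysis of the hindered geminal diester may be incomplete. Kinetic protonation at C2 may leave the cis isomer if equilibration is slow. Reversible cleavage of the C1–C2 bond in hot acid may erode the configuration at C1, and traces of air may oxidise the product to the naphthalene. The fallback separates decarboxylation from hydrolysis. It sets out from 19: a Krapcho dealkoxycarbonylation (LiCl, H2O, DMSO, 150 °C, short heating) removes one C2 ester and lets the remaining, readily enolised C2 ester settle in the trans arrangement, giving diethyl (1R,2S)-1-[6-(ethoxycarbonyl)-2-oxo-2H-pyran-4-yl]-6-hydroxy-7-methoxy-1,2-dihydronaphthalene-2,3-dicarboxylate F7. BBr3 in CH2Cl2 then gives diethyl (1R,2S)-1-[6-(ethoxycarbonyl)-2-oxo-2H-pyran-4-yl]-6,7-dihydroxy-1,2-dihydronaphthalene-2,3-dicarboxylate F8. The three unhindered esters are hydrolysed under milder acid (3 M aq HCl, dioxane, 80 °C), and the route is rejoined at 21.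

## Further compounds

F1 | step 8 | triethyl rac-1-[6-(ethoxycarbonyl)-2-oxo-2H-pyran-4-yl]-6-hydroxy-7-methoxynaphthalene-2,2,3(1H)-tricarboxylate | CCOC(=O)C1=Cc2cc(O)c(OC)cc2C(c2cc(C(=O)OCC)oc(=O)c2)C1(C(=O)OCC)C(=O)OCC
F2 | step 6 | ethyl 4-{[4-{[tert-butyl(dimethyl)silyl]oxy}-2-(dimethoxymethyl)-5-methoxyphenyl][(triethylsilyl)oxy]methyl}-2-oxo-2H-pyran-6-carboxylate (racemic) | CCOC(=O)c1cc(C(O[Si](CC)(CC)CC)c2cc(OC)c(O[Si](C)(C)C(C)(C)C)cc2C(OC)OC)cc(=O)o1
F3 | step 6 | ethyl 4-{[4-{[tert-butyl(dimethyl)silyl]oxy}-2-formyl-5-methoxyphenyl][(triethylsilyl)oxy]methyl}-2-oxo-2H-pyran-6-carboxylate (racemic) | CCOC(=O)c1cc(C(O[Si](CC)(CC)CC)c2cc(OC)c(O[Si](C)(C)C(C)(C)C)cc2C=O)cc(=O)o1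
F4 | step 6 | ethyl 4-{[4-{[tert-butyl(dimethyl)silyl]oxy}-5-methoxy-2-[(1E)-2,3,3-tris(ethoxycarbonyl)prop-1-en-1-yl]phenyl][(triethylsilyl)oxy]methyl}-2-oxo-2H-pyran-6-carboxylate (racemic) | CCOC(=O)C(C(=O)OCC)/C(C(=O)OCC)=C\c1cc(O[Si](C)(C)C(C)(C)C)c(OC)cc1C(O[Si](CC)(CC)CC)c1cc(C(=O)OCC)oc(=O)c1
F5 | step 4 | tert-butyl[5-(dimethoxymethyl)-2-methoxy-4-(4,4,5,5-tetramethyl-1,3,2-dioxaborolan-2-yl)phenoxy]dimethylsilane | COc1cc(B2OC(C)(C)C(C)(C)O2)c(C(OC)OC)cc1O[Si](C)(C)C(C)(C)C
F6 | step 2 | ethyl 4-(bromomethyl)-2-oxo-2H-pyran-6-carboxylate | CCOC(=O)c1cc(CBr)cc(=O)o1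
F7 | step 10 | diethyl (1R,2S)-1-[6-(ethoxycarbonyl)-2-oxo-2H-pyran-4-yl]-6-hydroxy-7-methoxy-1,2-dihydronaphthalene-2,3-dicarboxylate | CCOC(=O)C1=Cc2cc(O)c(OC)cc2[C@@H](c2cc(C(=O)OCC)oc(=O)c2)[C@@H]1C(=O)OCC
F8 | step 10 | diethyl (1R,2S)-1-[6-(ethoxycarbonyl)-2-oxo-2H-pyran-4-yl]-6,7-dihydroxy-1,2-dihydronaphthalene-2,3-dicarboxylate | CCOC(=O)C1=Cc2cc(O)c(O)cc2[C@@H](c2cc(C(=O)OCC)oc(=O)c2)[C@@H]1C(=O)OCC
A1 | alternative 1 | dimethyl (1R,2S)-1-(3,4-dihydroxyphenyl)-6,7-dimethoxy-1,2-dihydronaphthalene-2,3-dicarboxylate | COC(=O)C1=Cc2cc(OC)c(OC)cc2[C@@H](c2ccc(O)c(O)c2)[C@@H]1C(=O)OC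
A2 | alternative 1 | 4-[(1R,2S)-6,7-dimethoxy-2,3-bis(methoxycarbonyl)-1,2-dihydronaphthalen-1-yl]-2-oxo-2H-pyran-6-carboxylic acid | COC(=O)C1=Cc2cc(OC)c(OC)cc2[C@@H](c2cc(C(=O)O)oc(=O)c2)[C@@H]1C(=O)OC
A3 | alternative 2 | 3-[(1R,2S)-2,3-bis(ethoxycarbonyl)-6,7-dimethoxy-1,2-dihydronaphthalen-1-yl]prop-2-ynoic acid | CCOC(=O)C1=Cc2cc(OC)c(OC)cc2[C@@H](C#CC(=O)O)[C@@H]1C(=O)OCC
A4 | alternative 2 | tert-butyldimethyl(prop-2-yn-1-yloxy)silane | C#CCO[Si](C)(C)C(C)(C)C
A5 | alternative 2 | diethyl (1R,2S)-1-[6-({[tert-butyl(dimethyl)silyl]oxy}methyl)-2-oxo-2H-pyran-4-yl]-6,7-dimethoxy-1,2-dihydronaphthalene-2,3-dicarboxylate | CCOC(=O)C1=Cc2cc(OC)c(OC)cc2[C@@H](c2cc(CO[Si](C)(C)C(C)(C)C)oc(=O)c2)[C@@H]1C(=O)OCC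
A6 | alternative 3 | triethyl (3E,6S)-6-[6-(ethoxycarbonyl)-2-oxo-2H-pyran-4-yl]octa-3-ene-1,7-diyne-4,5,5-tricarboxylate | C#C[C@@H](c1cc(C(=O)OCC)oc(=O)c1)C(C(=O)OCC)(C(=O)OCC)/C(C(=O)OCC)=C\C#C
A7 | alternative 3 | 1,2-bis(4,4,5,5-tetramethyl-1,3,2-dioxaborolan-2-yl)ethyne | CC1(C)OB(C#CB2OC(C)(C)C(C)(C)O2)OC1(C)C
A8 | alternative 3 | triethyl (1R)-1-[6-(ethoxycarbonyl)-2-oxo-2H-pyran-4-yl]-6,7-bis(4,4,5,5-tetramethyl-1,3,2-dioxaborolan-2-yl)naphthalene-2,2,3(1H)-tricarboxylate | CCOC(=O)C1=Cc2cc(B3OC(C)(C)C(C)(C)O3)c(B3OC(C)(C)C(C)(C)O3)cc2[C@@H](c2cc(C(=O)OCC)oc(=O)c2)C1(C(=O)OCC)C(=O)OCC
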